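The amounts are 20 mM of substrate and 18.0 mM of partner, and the recipes part in how these go in.

common to all: time 40 h

| charge | substrate | partner | remark |
|---|---|---|---|
| oak | 20 mM | 18.0 mM | everything together at the start |
| maple | 20 mM | 18.0 mM (fed, over 25 h) | all else is in the flask from the start; the feed brings no volume worth counting |
| alder | 20 mM (fed, over 6.0 h) | 18.0 mM | all else is in the flask from the start; the feed brings no volume worth counting |
| ash | 20 mM | 18.0 mM (in portions, 2, over 25 h) | first portion at the start, last at 25 h |
| cedar | 20 mM (fed, over 25 h) | 18.0 mM | all else is in the flask from the start; the feed brings no volume worth counting |

    substrate + partner → target, rate k1*[substrate]^2*[partner]^0.5 (k1 = 15 M⁻¹·⁵ h⁻¹)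
    substrate ⇌ dormant form (K2 = 0.32, k2 = 0.065 h⁻¹)
    partner → decomposed reagent (k3 = 0.44 h⁻¹)

* the best flask by amount of target, in percent of the substrate charged; "all alike" if 1.5 percentage points covers them all (oak / maple / alder / ash / cedar / all alike)
* amount of target at the end, in percent of the substrate charged, oak
* amount of target at the end, in percent of the substrate charged, maple
* amount of target at the end, in percent of the substrate charged, alder
* amount of target at the end, in percent of the substrate charged, ash
* amount of target at the end, in percent of the substrate charged, cedar

- The quick number requested comes first, and the hunch sent with the request, taken here as the forecast, follows it. At the start in oak, decomposition removes partner at 7.92 mM h⁻¹ and coupling at 0.805 mM h⁻¹, so this reckoning lets partner decay undisturbed.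
- Free substrate is taken as 15.2 mM, the charge shared with the dormant form. The root of partner falls at half the decay constant, so a dose lasts about 4.55 h for coupling.
- The whole charge as one dose is then reckoned to give 2.10 mM of target. This burst yield, the coupling rate at the dose multiplied by that lasting time, is the quantity carried.
- In logarithms, the burst yield climbs 0.5 decade per decade of dose and 2 decades per decade of free substrate. Oak is reckoned at 10.5%, and ash, with its 2 portions, at 14.8%.
- Maple's feed is reckoned to hold partner near 1.64 mM for 25 h, which gives 17.4%.
- In alder and cedar, mean substrate over the lasting time is reckoned at half of what the feed brings in it. Squaring that mean is rough for a rising substrate, and it gives 2.62% for alder and 0.151% for cedar. The best flask reckons as maple.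
- The forecast gives 10.9% for oak, 15.7% for maple, 4% for alder, 12.1% for ash and 5.3% for cedar, with maple best: “The target is therefore limited by how much partner survives”. It names the same best flask as this reckoning, but its cedar stands higher.
- The simulation gives 10.5% for oak, 15.4% for maple, 4.05% for alder, 12.2% for ash and 0.553% for cedar, with maple best, as forecast.
- Maple's lead over cedar, 15 percentage points, comes in part from partner's decomposition acting together with the dormant form's return to substrate. The lead falls to 5.1 points in the run without decomposition and to 6.2 points in the run without the return. Maple's target equals 1.47 burst yields. For maple's feed over 7.50 h, the burst yield, scaled as for the feed over 25 h, gives 9.54%, and that simulated run stands at 12.0%.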